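The numbers in the tables come from a simulation for an exercise; noise was put on by code.

North, with less partner than east, has reacted 50.6% of its substrates at 10.0 min, while east has reacted 95.8%.

the same everywhere: left-handed substrate 0.50 M; right-handed substrate 0.50 M; precatalyst 4.5 mM

|  | partner | added ligand | remark | time |
|---|---|---|---|---|
| north | 0.50 M | 4 mM | run made earlier |  |
| east | 1.1 M | 4 mM | run made earlier |  |
| flask | 0.750 M | 4.0 mM |  | 10 min |

- north (time / min: left-handed substrate / %, right-handed substrate / %, left-handed product / %): 1.33: 35.1, 43.2, 16.4; 3.00: 24.1, 35.3, 21.8; 4.00: 19.9, 34.3, 23.8; 6.00: 19.8, 32.5, 24.5; 8.00: 17.0, 32.4, 24.2; 10.0: 17.1, 32.3, 26.1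
- east (time / min: left-handed substrate / %, right-handed substrate / %, left-handed product / %): 0.500: 34.7, 42.4, 14.2; 1.50: 13.0, 28.6, 33.3; 3.00: 3.7, 15.4, 39.4; 4.00: 2.0, 13.4, 42.8; 6.00: 2.2, 9.9, 45.4; 8.00: 0, 7.6, 46.1; 10.0: 0.8, 3.4, 47.8

(each reading ± 1 percentage point)

- catalyst is single-handed; left-handed substrate and right-handed substrate are mirror images of each other, charged as a racemate, each of them at the stated concentration
- the analysis behind the earlier runs scatters by 1 percentage point, standard deviation
- an excess is below zero if the other one leads

- part of the left-handed substrate and right-handed substrate charged together that has reacted at 10 min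
- excess of left-handed product over right-handed product in the product at 10 min
- excess of right-handed substrate over left-handed substrate among what is left of the two at 10 min

The number to know well is the partner cap, the charged [partner] divided by both substrates charged together: 75.0% for the flask, 50.0% for north and 110% for east. North's conversion stands beside its cap, so partner is the limiting reagent there. An error of 10% in that charge moves the flask's cap by 7.5 percentage points.

The rate is tested by a mean. North's mean rate up to 4.00 min, carried over to the flask, gives an estimated 6.55 min to the cap; east's mean rate up to 3.00 min gives an estimated 2.78 min. Both estimates are shorter than 10 min. A mean hides the slowing, but north's span already covers 91.6% of its cap. Precatalyst and added ligand are charged alike in the flask and north.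

The split needs the readings. North's left-handed product reads half of its product at 10.0 min, so the flask's product excess should lie near zero. North's remaining substrates read a selectivity factor of 2.46, so right-handed substrate should lead in the flask. This reckoning puts the flask's conversion at its cap.

The forecast, holding that “partner is used 1:1 and runs out”, gives 75%, 1% and 57%. The flask gives 73.4%, −0.0971% and 55.2%.

    left-handed product ⇌ right-handed product (k = 0.0101 s⁻¹)
    partner + catalyst + left-handed substrate → catalyst + left-handed product (k = 17.9 L² mol⁻² s⁻¹)
    catalyst + added ligand ⇌ idle complex (K = 590 L mol⁻¹, k = 55.7 L mol⁻¹ s⁻¹)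
    partner + precatalyst → catalyst + spent reagent (k = 0.0295 L mol⁻¹ s⁻¹)
    partner + catalyst + right-handed substrate → catalyst + right-handed product (k = 7.45 L² mol⁻² s⁻¹)

The flask stands 1.6 points below its cap. At 10.0 min, 1.6% of its partner charge is left, worth 1.2 points of the substrates, and 0.00417 M of spent reagent is worth 0.42 points. A neighbouring flask, the same but with 0.45 M of partner, has a cap of 45.0%. At 10 min it has reacted 44.5%, with 0.25% of its partner left and right-handed substrate ahead by 25.1%.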